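Numbering used throughout: ring carbons C1 (formyl-bearing), C2 (side chain), C3 (OH), C4 (OMe), C5 (H), C6 (OH); side chain C1' (benzylic CH2), C2' (CH–OAc), C3'–C13' (undecyl).

## Analysis of the target

Compound 9 is a pentasubstituted benzaldehyde with no ring other than the benzene ring. C1 carries the formyl group, C2 the chain, C3 a hydroxyl, C4 the methoxy group, C5 the only ring hydrogen and C6 the second hydroxyl. C2' (R) is the only stereocentre. It is separated from the ring by C1', so nothing in the molecule can control it and it has to be bought or set by a reagent.

The hydroxyls on C3 and C6 are para to each other, so the ring is the reduced form of a 1,4-benzoquinone. In that quinone C2 is a ring CH that is β to both the formyl carbon on C1 and the C6 carbonyl, whereas C5 is the β-carbon of the C4 enol ether. The chain C1'–C13' with its oxygen on C2' is the skeleton of 3-hydroxytetradecanoic acid (compound 1) minus the carboxyl carbon.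

Sensitive groups are the air-oxidisable hydroquinone, the aldehyde and the secondary acetate, which can be lost or can migrate to the C3 phenol under base. A free C2' hydroxyl would also close onto the C1 formyl group to give a six-membered lactol. The difficulty is therefore density rather than size: five different substituents in a fixed order around one ring, and four oxygen functions in three states (OH, OMe, OAc). Any aryl-metal route must mask both phenols and the aldehyde and then unmask them without touching the acetate.

## Retrosynthetic reasoning

**9 ⇒ 8.** Only the two O–H bonds on C3 and C6 are removed: the hydroquinone 9 is taken back to the quinone 8. This changes the ring from a nucleophile into an electrophile and makes phenol protection unnecessary. The forward reaction is a mild two-electron reduction that must leave the aldehyde and the acetate alone.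

**8 ⇒ 7 + 3.** The C2–C1' bond, the only bond between ring and chain, is cut homolytically. This is the same bond the textbook route forms, but with the roles of both partners inverted: the ring carbon C2 is the acceptor (a quinone CH) and C1' is a nucleophilic primary radical generated by oxidative decarboxylation of the acid 3. What is gained:
- the ring partner 7 already holds the formyl group, the methoxy group and both ring oxygens, and needs no halogen, metal or protecting group;
- the chain partner 3 brings the stereocentre and the acetate in their final form.

The forward reaction has to add the radical at C2 and not at C5, and has to be faster than any rearrangement of the β-acetoxy radical.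

**3 ⇒ 1.** The acetyl–O bond on C2' is cut. The acetate is put on before the coupling, when neither a phenol nor an aldehyde is present, so the selectivity problem of acetylating a secondary alcohol beside two phenols never arises. The carboxyl group passes through the mixed anhydride 2, which is hydrolysed on work-up. The stereocentre comes from the chiral pool with 1, and its descriptor does not change on the way to 9.

**7 ⇒ 6 ⇒ 4.** The quinone 7 is the oxidised form of the hydroquinone aldehyde 6. In 6 the C–O bond at the carbon that becomes C3 of the target is cut, leading back through the aryl sulfate 5 to the commercial salicylaldehyde 4. Compound 4 already has the formyl group, one hydroxyl and the methoxy group in the right relation. The forward reaction must hydroxylate para to the phenol.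

## Alternatives that were turned down

**Alternative 1: the textbook cut.** The C2–C1' bond is cut heterolytically with the ring as the nucleophile. Bromine–lithium exchange on the bis(methoxymethyl)-protected aryl bromide A1, followed by copper- or Lewis-acid-assisted opening of the enantiopure terminal epoxide A2 at its CH2 carbon, would give the homobenzylic alcohol A3. A3 then needs formylation at C1, acetylation and removal of both acetal protecting groups. It was turned down because the polar reactivity dictates the whole sequence:
- The organolithium steps exclude the acetate and free phenols, so the formyl group must go in before acetylation. At that point the C2' hydroxyl and the new aldehyde collapse to a lactol unless another temporary group is added.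
- The final acidic unmasking must spare an acetate that sits within reach of a newly freed phenol.
- A1 is several steps from a commercial phenol, and both its bromination and the later ortho-metalation are regiochemically ambiguous on a ring with three oxygen substituents.
- A2 needs a kinetic resolution.

The count reaches about ten steps with four protecting-group operations.

**Alternative 2: the benzylic cut with lactone closure.** The C1'–C2' bond is cut. Lateral lithiation of the ortho-toluate A4 and addition to the C12 aldehyde A5 would close directly to the 3-undecyl-3,4-dihydroisocoumarin A6, which holds C1 at the acid level and ties the C2' oxygen to it. It was turned down on three counts: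
- The benzylic anion adds to an unhindered, enolisable aldehyde with no element of facial control, so A6 is racemic and needs a resolution or an asymmetric redox detour.
- A4 is not commercial, and putting its methyl group on C2 poses the same regiochemical problem as the chain itself.
- The lactone is a trap. Reduction stops at the lactol A7, whose acetylation gives the anomeric acetate. Reaching the open acetoxy aldehyde needs full reduction, differentiation of two alcohols, acetylation, deprotection and re-oxidation.

**Alternative 3: building the ring.** The ring bonds C2–C3 and C1–C6 are cut. Addition of lithiated vinyl iodide A9 to the semisquarate A8 gives the 4-alkenyl-4-hydroxycyclobutenone A10. Thermolysis (4π ring opening to a dienylketene, 6π closure, tautomerisation; a Moore-type ring expansion) would deliver the hydroquinone with all five substituents placed by the connectivity of A10. This is the most elegant answer to the substitution pattern, but it was turned down because it spends its power on the cheap part of the molecule: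
- The ring can be bought with the formyl, methoxy and one hydroxyl group already in place.
- A9, a geometrically defined trisubstituted vinyl iodide carrying the silyl-protected stereocentre and an acetal, would take six or more steps, and A8 two more.
- The organolithium step again forbids the acetate, so the silyl ether must be exchanged for acetate after the hydroquinone has appeared, which brings back phenol protection.

The route would exceed twelve steps.

Key step: step 4

Remark on the chemistry: (R)-3-hydroxytetradecanoic acid (the 3-hydroxymyristic acid of lipid A) is taken as a purchasable, enantiopure chiral-pool material. Its C3 maps onto C2' of the target with the same spatial arrangement and the same descriptor (R).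

## Route

Step 1
Reactants: 1 (R)-3-hydroxytetradecanoic acid
Product: 3 (R)-3-acetoxytetradecanoic acid, via acetic 3-acetoxytetradecanoic mixed anhydride 2 (not isolated)
Conditions: Ac2O (3 equiv), pyridine, 0 → 20 °C; then H2O, THF, 20 °C; 1 M HCl wash
Reagents that add atoms: acetic anhydride, CC(=O)OC(C)=O
Why: Pyridine-mediated O-acetylation (nucleophilic acyl substitution) of the secondary alcohol; the carboxyl group is drawn into the mixed anhydride 2, which the aqueous pyridine quench should cleave at its less hindered acetyl carbonyl, so water adds no heavy atom to 3. The C3–O bond is never broken, so the (R) configuration of 1 is retained; this is where the only stereocentre of the target enters the route.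

Step 2
Reactants: 4 2-hydroxy-4-methoxybenzaldehyde
Product: 6 2,5-dihydroxy-4-methoxybenzaldehyde, via potassium aryl sulfate 5 (not isolated)
Conditions: K2S2O8 (1.1 equiv), 10% aq KOH, 0 → 20 °C; HCl to pH 4, Et2O wash (recovers 4); then conc. HCl, 80 °C
Reagents that add atoms: potassium peroxodisulfate, [K+].[K+].[O-]S(=O)(=O)OOS(=O)(=O)[O-]
Why: Elbs peroxodisulfate oxidation: the phenolate of 4 attacks the peroxide O–O bond through the ring carbon para to the phenolate oxygen (also ortho to the methoxy group) to give aryl sulfate 5, whose S–O bond is hydrolysed in hot acid. The para position is free and doubly activated, and the non-enolisable aldehyde should survive the cold alkaline medium.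

Step 3
Reactants: 6 2,5-dihydroxy-4-methoxybenzaldehyde
Product: 7 4-methoxy-3,6-dioxocyclohexa-1,4-diene-1-carbaldehyde (2-formyl-5-methoxy-1,4-benzoquinone)
Conditions: Ag2O (3 equiv), anhydrous Na2SO4, Et2O, 20 °C, dark; filter (Celite), concentrate cold, use at once
Reagents that add atoms: none
Why: Two-electron oxidation of a hydroquinone to the 1,4-benzoquinone by silver(I) oxide under neutral, anhydrous conditions, the standard entry to formyl-1,4-benzoquinones; the drying agent takes up the water formed, which could otherwise add to the strongly electrophilic product.

Step 4
Reactants: 3 (R)-3-acetoxytetradecanoic acid; 7 4-methoxy-3,6-dioxocyclohexa-1,4-diene-1-carbaldehyde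
Product: 8 (2R)-1-(2-formyl-5-methoxy-3,6-dioxocyclohexa-1,4-dien-1-yl)tridecan-2-yl acetate
Conditions: 7 (2 equiv), AgNO3 (0.3 equiv), (NH4)2S2O8 (1.5 equiv, added over 1 h), MeCN/H2O 1:1, 65 °C, N2
Reagents that add atoms: none
Why: This is a Jacobsen–Torssell (Minisci-type) decarboxylative alkylation of a quinone: Ag(I) is oxidised by peroxodisulfate to Ag(II), which oxidises the carboxylate of 3 and releases CO2 and the primary radical •CH2–CH(OAc)–C11H23. This nucleophilic radical should add to the ring CH of 7 next to the formyl-bearing carbon, and the adduct radical, stabilised by the ring carbonyl and the formyl group, is oxidised and loses a proton to restore the quinone with the new C2–C1' bond. The closest known reaction type is the silver/peroxodisulfate alkylation of benzo- and naphthoquinones with aliphatic carboxylic acids. No ring is closed and no new stereocentre is formed; the (R) centre sits β to the radical carbon, never becomes trigonal and is carried over unchanged. The step needs regioselectivity between the two free ring positions of 7: the CH next to the methoxy-bearing carbon is the electron-rich β-carbon of an enol ether and should repel a nucleophilic radical, while the CH next to the formyl-bearing carbon is the β-position of a doubly activated acceptor. It also needs the bimolecular addition to outrun the slow 1,2-acetoxy shift and 1,5-hydrogen transfer of the radical, which is served by keeping 7 in excess and concentrated. The acidic medium keeps the acetate in place and disfavours loss of acetic acid from the vinylogously acidic C1' methylene of 8.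

Step 5
Reactants: 8 (2R)-1-(2-formyl-5-methoxy-3,6-dioxocyclohexa-1,4-dien-1-yl)tridecan-2-yl acetate
Product: 9 (2R)-1-(2-formyl-3,6-dihydroxy-5-methoxyphenyl)tridecan-2-yl acetate
Conditions: Na2S2O4 (3 equiv), EtOAc/H2O (pH 6 phosphate buffer), 20 °C, Ar
Reagents that add atoms: none
Why: Dithionite reduction of a 1,4-benzoquinone to the hydroquinone, a fast two-electron, two-proton transfer at room temperature that should leave the aryl aldehyde and the alkyl acetate untouched; the weakly acidic buffer avoids base-induced loss of acetic acid from 8 and acetyl migration to the C3 phenol in 9. No stereocentre is affected.

## Compound list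

1 | (R)-3-hydroxytetradecanoic acid | CCCCCCCCCCC[C@H](CC(=O)O)O | starting material
2 | acetic (3R)-3-acetoxytetradecanoic anhydride | CCCCCCCCCCC[C@H](CC(=O)OC(C)=O)OC(C)=O | intermediate
3 | (R)-3-acetoxytetradecanoic acid | CCCCCCCCCCC[C@H](CC(=O)O)OC(C)=O | intermediate
4 | 2-hydroxy-4-methoxybenzaldehyde | COc1ccc(C=O)c(O)c1 | starting material
5 | potassium 4-formyl-5-hydroxy-2-methoxyphenyl sulfate | COc1cc(O)c(C=O)cc1OS(=O)(=O)[O-].[K+] | intermediate
6 | 2,5-dihydroxy-4-methoxybenzaldehyde | COc1cc(O)c(C=O)cc1O | intermediate
7 | 4-methoxy-3,6-dioxocyclohexa-1,4-diene-1-carbaldehyde | COC1=CC(=O)C(C=O)=CC1=O | intermediate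
8 | (2R)-1-(2-formyl-5-methoxy-3,6-dioxocyclohexa-1,4-dien-1-yl)tridecan-2-yl acetate | CCCCCCCCCCC[C@H](CC1=C(C=O)C(=O)C=C(OC)C1=O)OC(C)=O | intermediate
9 | (2R)-1-(2-formyl-3,6-dihydroxy-5-methoxyphenyl)tridecan-2-yl acetate | CCCCCCCCCCC[C@H](Cc1c(O)c(OC)cc(O)c1C=O)OC(C)=O | target

## Step count and uncertain steps

Total step count: 5. Longest linear sequence: 4 steps (4 → 6 → 7 → 8 → 9, steps 2 to 5); the chain branch 1 → 3 is one step and joins at step 4.

**Step 4 (key step).** Four processes could go wrong:
- Competing consumption of 7 in the hot, aqueous, oxidising medium (hydration and conjugate addition of water, or oxidation of the formyl C–H by Ag(II) or sulfate radical anion) before the alkyl radical is captured.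
- Radical attack at the other ring CH or at a quinone oxygen.
- 1,2-Acetoxy shift of the radical before capture, which would give the regioisomeric chain.
- Loss of acetic acid from 8 through its quinone-methide tautomer during work-up.

Fallback, setting out from 3 and coming back at 8: the acid 3 is condensed with 1-hydroxypyridine-2(1H)-thione (DCC, CH2Cl2, 0 °C, dark) to the O-acyl thiohydroxamate (Barton ester) F1. F1 is photolysed with a tungsten lamp in CH2Cl2 at 0 to 20 °C in the presence of excess 7. The same primary radical is then formed in a neutral, anhydrous, non-oxidising chain. The adduct radical should capture the 2-pyridylthio group to give the thioether F2 (mixture of ring diastereomers). F2 should lose pyridine-2-thione on silica, since the ring C–H next to the new chain is α to a carbonyl, and so return to the route at 8.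

**Step 3.** The isolated formylquinone 7 is a strong electrophile, and decomposition (self-condensation, addition of adventitious water) during concentration or storage is the likely failure. Fallback, setting out from 6 and coming back at 8: 7 is not isolated. 6 is oxidised in the flask of step 4 with one extra equivalent of peroxodisulfate and the silver salt at 20 °C before 3 is added and the mixture is warmed, so that 7 is generated and consumed in one pot (no new compound: F0).

**Step 2.** The Elbs oxidation is prone to incomplete conversion, to over-oxidation of the electron-rich product to polymeric material and to some ortho attack. Fallback, setting out from 4 and coming back at 6: bromination para to the phenol (NBS, MeCN, 0 °C) to 5-bromo-2-hydroxy-4-methoxybenzaldehyde F3, then copper-catalysed hydroxylation of the aryl bromide (CuI, 8-hydroxyquinoline, KOH, DMSO/H2O, 100 °C, acidic work-up) to 6.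

**Step 5.** The reduction itself is reliable. The risk lies in handling: loss of acetic acid from 8 on silica or on standing before reduction, and air re-oxidation of 9 during purification. Fallback, setting out from 3 and 7 and coming back at 9: 8 is not isolated. The cooled mixture of step 4 is extracted and the extract is shaken at once with buffered dithionite. 9 is then purified under argon, and the co-formed 6 (from excess 7) is removed by its much higher polarity and can be recycled into step 3 (no new compound: F0).

## Further compounds

F1 | step 4 | 2-thioxopyridin-1(2H)-yl (R)-3-acetoxytetradecanoate | CCCCCCCCCCC[C@H](CC(=O)On1ccccc1=S)OC(C)=O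
F2 | step 4 | (2R)-1-[2-formyl-5-methoxy-3,6-dioxo-2-(pyridin-2-ylsulfanyl)cyclohex-4-en-1-yl]tridecan-2-yl acetate (mixture of ring diastereomers) | CCCCCCCCCCC[C@H](CC1C(=O)C(OC)=CC(=O)C1(C=O)Sc1ccccn1)OC(C)=O
F0 | step 3 | none | none
F3 | step 2 | 5-bromo-2-hydroxy-4-methoxybenzaldehyde | COc1cc(O)c(C=O)cc1Br
F0 | step 5 | none | none
A1 | alternative 1 | 1-bromo-3-methoxy-2,5-bis(methoxymethoxy)benzene | COCOc1cc(OC)c(OCOC)c(Br)c1
A2 | alternative 1 | (R)-2-undecyloxirane | CCCCCCCCCCC[C@@H]1CO1
A3 | alternative 1 | (R)-1-[3-methoxy-2,5-bis(methoxymethoxy)phenyl]tridecan-2-ol | CCCCCCCCCCC[C@H](Cc1cc(OCOC)cc(OC)c1OCOC)O
A4 | alternative 2 | methyl 4-methoxy-3,6-bis(methoxymethoxy)-2-methylbenzoate | COC(=O)c1c(C)c(OCOC)c(OC)cc1OCOC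
A5 | alternative 2 | dodecanal | CCCCCCCCCCCC=O
A6 | alternative 2 | rac-6-methoxy-5,8-bis(methoxymethoxy)-3-undecylisochroman-1-one | CCCCCCCCCCCC1Cc2c(OCOC)c(OC)cc(OCOC)c2C(=O)O1
A7 | alternative 2 | 6-methoxy-5,8-bis(methoxymethoxy)-3-undecylisochroman-1-ol (mixture of stereoisomers) | CCCCCCCCCCCC1Cc2c(OCOC)c(OC)cc(OCOC)c2C(O)O1
A8 | alternative 3 | 3-methoxycyclobut-3-ene-1,2-dione | COC1=CC(=O)C1=O
A9 | alternative 3 | (R,E)-tert-butyl[(3-iodo-1,1-dimethoxyhexadec-2-en-5-yl)oxy]dimethylsilane | CCCCCCCCCCC[C@H](C/C(I)=C\C(OC)OC)O[Si](C)(C)C(C)(C)C
A10 | alternative 3 | 4-[(2E,5R)-5-(tert-butyldimethylsilyloxy)-1,1-dimethoxyhexadec-2-en-3-yl]-4-hydroxy-3-methoxycyclobut-2-en-1-one (both configurations at the ring carbinol) | CCCCCCCCCCC[C@H](C/C(=C\C(OC)OC)C1(O)C(OC)=CC1=O)O[Si](C)(C)C(C)(C)C
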